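The numbers in the tables stem from a simulated flask with constants of no real substance; the scatter is artificial.

Of the second nucleophile charged to the eta run, 0.0335 M is left at 120 min, reckoned as one second nucleophile per other capture product. That leftover carries the argument: the readings are flat from 15.0 min and sum to about the charge, so each run gives one finished split of the dissolved solid substrate between target and other capture product.

in all of them: gas 30 mM (held)
- eta: solid substrate 0.10 M; second nucleophile 0.070 M; run made earlier
- epsilon: solid substrate 0.10 M; second nucleophile 0.16 M; run made earlier
- delta: solid substrate 0.15 M; second nucleophile 0.105 M; run made earlier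
- flask: solid substrate 0.10 M; second nucleophile 0.105 M; time 1.5 h

| run | time / min | target / % | other capture product / % |
|---|---|---|---|
| eta | 15.0 | 64.1 | 37.2 |
| eta | 40.0 | 63.7 | 36.5 |
| eta | 80.0 | 63.4 | 36.8 |
| eta | 120 | 63.6 | 36.5 |
| epsilon | 15.0 | 42.1 | 58.4 |
| epsilon | 40.0 | 41.6 | 58.6 |
| epsilon | 80.0 | 41.8 | 58.5 |
| epsilon | 120 | 42.0 | 58.3 |
| delta | 15.0 | 56.3 | 43.4 |
| delta | 40.0 | 57.0 | 42.9 |
| delta | 80.0 | 55.9 | 43.5 |
| delta | 120 | 56.7 | 43.1 |

(standard deviation of a reading: 0.3 percentage points)

- ratio of target to other capture product at 25 s
- ratio of target to other capture product at 6.0 min
- ratio of target to other capture product at 1.5 h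

- solid, in amounts per volume of the solution: solid substrate
- the numbers in the tables scatter by 0.3 percentage points (one standard deviation)
- at the start none of the gas is in solution
- at the start none of the solid substrate is in solution

Let P be target, Q other capture product, D the second nucleophile present, N its charge and S the solid substrate charged, each in M. The reckoning here takes the rate of target over the rate of other capture product as c/D, so that:

dP/dQ = c/D, with D = N − Q

P = c ln[N/(N − Q)], with P + Q = S

The three leftovers give c as 0.0863 M, 0.0927 M and 0.0889 M as readings, with a mean of 0.0893 M. This c is the capture constant, a fitted concentration that sets target capture against other capture in the reckoned line, and it is a reading from finished yields.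

In this reckoning the flask starts at a rate ratio of 0.851. Held there, it would give Q = 0.0540 M, but the P this leaves returns Q = 0.0422 M from the integrated line. Taking the midpoint, then the midpoint with what that returns, gives Q = 0.0472 M. The falling D therefore raises the rate ratio by a factor of 1.82, to 1.54, and the accumulated ratio at 1.5 h is 1.12. Gas starts at none in solution, and the readings begin at 15.0 min, so this reckoning stands for the end of the flask and not for 25 s.

The forecast gives 0.6, 0.97 and 1.12, adding that “the 25 s and 6 min values are guesses with wide ranges”.

The flask gives 0.361 at 25 s, 1.07 at 6.0 min and 1.12 at 1.5 h.

    starting material → intermediate (k = 0.0200 s⁻¹)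
    first nucleophile + intermediate → target (k = 95.0 L mol⁻¹ s⁻¹)
    second nucleophile + intermediate → other capture product (k = 26.0 L mol⁻¹ s⁻¹)
    second nucleophile → decomposition product (k = 6.70 × 10⁻⁶ s⁻¹)
    gas ⇌ first nucleophile, rate k5*(csat - [first nucleophile]) (kL = 0.0280 s⁻¹)
    solid substrate ⇌ starting material, rate k6*(cs6 - [starting material]) while solid is left; crystals form when [starting material] > cs6 (solubility = 0.0840 M, k = 0.00400 s⁻¹)

The neighbouring flask is charged with 0.040 M of solid substrate and the flask's second nucleophile, so it starts from the same reckoned rate ratio. With the same c, its Q comes to 0.0206 M, which raises the rate ratio by a factor of 1.24, less than the flask's 1.82, and gives an accumulated ratio of 0.942. Simulated, the neighbouring flask ends with target at 47.8% of its solid substrate and a ratio of 0.917.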